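**Strategy.** The alcohol part is a 4,5-seco-caryophyllene: the ketone carbon and the OCH2 carbon are the ends of a cleaved ring alkene, so the cyclobutane (CMe2, CH2, two CH) with the methylene-bearing carbon on C1 maps onto a folded farnesyl chain. The route rests on an enzymatic cation–olefin bicyclization: (−)-β-caryophyllene synthase, a class 1 sesquiterpene cyclase, ionizes achiral, acyclic (2E,6E)-farnesyl diphosphate and, after 1,11-closure, forms the cyclobutane bond between the two ring CH carbons (C1–C2 of the cyclobutane; farnesyl C2–C10), setting both stereocentres, the trans ring fusion and the exocyclic methylene at once. Ozonolysis of the strained ring alkene, aldehyde-selective reduction and esterification with linoleic acid complete the synthesis.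

Key step: step 3

Assumption: the cyclase is used as a purified recombinant protein (QHS1 gene of Artemisia annua expressed in E. coli) and counts as a catalyst; the target has the (1R,9S) ring configuration of natural (−)-β-caryophyllene, which this enzyme delivers.

**Step 1**
Reactants: 1 (2E,6E)-farnesol
Product: 2 (2E,6E)-farnesyl bromide
Conditions: PBr3, Et2O, −10 → 0 °C
Reagents that add atoms: phosphorus tribromide, BrP(Br)Br
Why: PBr3 bromination of a primary allylic alcohol: the hydroxyl is activated as a phosphite ester and displaced by bromide at C1 (SN2) at low temperature, so neither allylic transposition nor E/Z scrambling is expected.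

**Step 2**
Reactants: 2 (2E,6E)-farnesyl bromide
Product: 3 (2E,6E)-farnesyl diphosphate, tris(ammonium) salt
Conditions: (Bu4N)3HP2O7 (excess), MeCN, rt; then Dowex 50WX8 (NH4+ form), aq. NH4HCO3/iPrOH; lyophilization
Reagents that add atoms: tris(tetrabutylammonium) hydrogen diphosphate, CCCC[N+](CCCC)(CCCC)CCCC.CCCC[N+](CCCC)(CCCC)CCCC.CCCC[N+](CCCC)(CCCC)CCCC.OP(=O)([O-])OP(=O)([O-])[O-]; ammonium hydrogen carbonate, [NH4+].OC([O-])=O
Why: Poulter-type diphosphorylation: SN2 displacement of the primary allylic bromide by the poorly solvated diphosphate anion in MeCN, with excess nucleophile to suppress double alkylation and cation exchange to give the enzyme-compatible ammonium salt.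

**Step 3**
Reactants: 3 (2E,6E)-farnesyl diphosphate, tris(ammonium) salt
Product: 6 (−)-β-caryophyllene [(1R,4E,9S)-4,11,11-trimethyl-8-methylidenebicyclo[7.2.0]undec-4-ene], via humulyl cation 4 (not isolated), via caryophyllenyl cation 5 (not isolated)
Conditions: (−)-β-caryophyllene synthase (EC 4.2.3.57, class 1 sesquiterpene cyclase, recombinant QHS1), MgCl2, DTT, HEPES buffer pH 7.5, glycerol, pentane overlay, 30 °C; AgNO3–silica chromatography
Reagents that add atoms: none
Why: (farnesyl numbering) The divalent magnesium ions bound at the aspartate-rich motifs of the cyclase ionize the diphosphate of 3, the allyl cation carbon C1 is captured by the distal C10=C11 bond at C11 (eleven-membered ring, 11-endo-trig with respect to that alkene) to give humulyl cation 4, the C2=C3 bond then attacks cationic C10 through C2 (four-membered ring, 4-exo-trig with respect to the C2=C3 alkene; the same bond cuts the eleven-membered ring down to the nine-membered one) to give tertiary cation 5, and loss of a proton from the C3 methyl group leaves the exocyclic methylene. The closest known reaction type is the ionization-initiated cation–olefin polycyclization of class 1 terpene cyclases, and this is the native reaction of (−)-β-caryophyllene synthase on its native substrate. Both new stereocentres, farnesyl C2 and C10 (the two cyclobutane CH carbons), are set by catalyst control: the chiral active-site contour holds one helical fold of the humulyl ring, so the C2=C3 bond should meet C10 on a single face and the trans-fused (1R,9S) bicycle should form as one enantiomer from an achiral substrate. The 4E geometry of the nine-membered ring is inherited from the 6E alkene of 3. The step needs 1,11- over 1,10-closure, closure of the strained four-membered ring in preference to proton loss from 4 (which would give α-humulene, the expected minor co-product removed on AgNO3–silica), and final proton loss from the methyl group and not from a ring CH2; the 2E geometry of 3 lets C1 reach C11 without prior isomerization, and the enzyme pocket, which shields the secondary cation from water and base until the C2=C3 bond has added, secures the rest.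

**Step 4**
Reactants: 6 (−)-β-caryophyllene
Product: 8 4-[(1S,2R)-3,3-dimethyl-2-(3-oxobutyl)cyclobutyl]pent-4-enal, via secondary ozonide 7 (not isolated)
Conditions: O3 (1.0 equiv, titrated solution), CH2Cl2, −78 °C; then PPh3, −78 °C → rt
Reagents that add atoms: ozone, [O-][O+]=O
Why: Criegee ozonolysis with a single equivalent of ozone: the strained, trisubstituted trans-alkene of the nine-membered ring should react far faster with the electrophilic 1,3-dipole than the 1,1-disubstituted exocyclic methylene, and PPh3 reduces ozonide 7 to the keto aldehyde without touching the two ring stereocentres, neither of which is α to a carbonyl.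

**Step 5**
Reactants: 8 4-[(1S,2R)-3,3-dimethyl-2-(3-oxobutyl)cyclobutyl]pent-4-enal
Product: 9 4-[(1S,2R)-3,3-dimethyl-2-(3-oxobutyl)cyclobutyl]pent-4-en-1-ol
Conditions: NaBH4 (substoichiometric), EtOH/CH2Cl2 (3:7), −78 °C; then H2O
Reagents that add atoms: none
Why: Chemoselective borohydride reduction: at −78 °C in EtOH/CH2Cl2 the aldehyde should be reduced much faster than the less electrophilic methyl ketone, and no stereocentre is created.

**Step 6**
Reactants: 9 4-[(1S,2R)-3,3-dimethyl-2-(3-oxobutyl)cyclobutyl]pent-4-en-1-ol; 10 linoleic acid [(9Z,12Z)-octadeca-9,12-dienoic acid]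
Product: 11 4-[(1S,2R)-3,3-dimethyl-2-(3-oxobutyl)cyclobutyl]pent-4-en-1-yl (9Z,12Z)-octadeca-9,12-dienoate (IN0146)
Conditions: DCC, DMAP (cat.), CH2Cl2, 0 °C → rt, argon, dark
Reagents that add atoms: none
Why: Steglich esterification: carbodiimide activation with DMAP acyl transfer should acylate the primary alcohol under neutral conditions that leave the skipped Z,Z-diene, the ketone, the exocyclic alkene and both stereocentres untouched.

**Compound list**
1 | (2E,6E)-farnesol | CC(C)=CCC/C(C)=C/CC/C(C)=C/CO | starting material
2 | (2E,6E)-farnesyl bromide | CC(C)=CCC/C(C)=C/CC/C(C)=C/CBr | intermediate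
3 | (2E,6E)-farnesyl diphosphate, tris(ammonium) salt | CC(C)=CCC/C(C)=C/CC/C(C)=C/COP(=O)([O-])OP(=O)([O-])[O-].[NH4+].[NH4+].[NH4+] | intermediate
4 | humulyl cation (enzyme-bound, secondary cation at farnesyl C10) | C/C1=C\CC(C)(C)[CH+]CC/C(C)=C/CC1 | intermediate
5 | caryophyllenyl cation (enzyme-bound, tertiary cation at farnesyl C3) | C/C1=C\CC[C+](C)[C@H]2CC(C)(C)[C@@H]2CC1 | intermediate
6 | (−)-β-caryophyllene, (1R,4E,9S)-4,11,11-trimethyl-8-methylidenebicyclo[7.2.0]undec-4-ene | C/C1=C\CCC(=C)[C@H]2CC(C)(C)[C@@H]2CC1 | intermediate
7 | secondary ozonide (1,2,4-trioxolane) across C4–C5 of 6, trioxolane configuration not assigned | CC12OOC(O1)CCC(=C)[C@H]1CC(C)(C)[C@@H]1CC2 | intermediate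
8 | 4-[(1S,2R)-3,3-dimethyl-2-(3-oxobutyl)cyclobutyl]pent-4-enal | C=C(CCC=O)[C@H]1CC(C)(C)[C@@H]1CCC(C)=O | intermediate
9 | 4-[(1S,2R)-3,3-dimethyl-2-(3-oxobutyl)cyclobutyl]pent-4-en-1-ol | C=C(CCCO)[C@H]1CC(C)(C)[C@@H]1CCC(C)=O | intermediate
10 | linoleic acid, (9Z,12Z)-octadeca-9,12-dienoic acid | CCCCC/C=C\C/C=C\CCCCCCCC(=O)O | starting material
11 | 4-[(1S,2R)-3,3-dimethyl-2-(3-oxobutyl)cyclobutyl]pent-4-en-1-yl (9Z,12Z)-octadeca-9,12-dienoate (IN0146) | C=C(CCCOC(=O)CCCCCCC/C=C\C/C=C\CCCCC)[C@H]1CC(C)(C)[C@@H]1CCC(C)=O | target

**Step count.** Total: 6 steps. Longest linear sequence: 6 steps (1 → 11); linoleic acid 10 enters in the last step.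

**Steps most likely to fail**

Step 3. Turnover may stall through inhibition by the released diphosphate and by the amphiphilic substrate, the allylic diphosphate may hydrolyse in the buffer, and the monocyclic cation may lose a proton before the four-membered ring closes. The fallback sets out from 1 and comes back at 6, replacing chemical diphosphorylation and bolus feeding by a coupled kinase–cyclase cascade in one vessel. Farnesol 1 is phosphorylated by a promiscuous prenol kinase of the diacylglycerol-kinase family (the kind that phosphorylates undecaprenol) to (2E,6E)-farnesyl monophosphate F1. An isopentenyl phosphate kinase variant with a widened pocket then gives (2E,6E)-farnesyl diphosphate F2 (ATP recycled from phosphoenolpyruvate by pyruvate kinase, MgCl2, buffer pH 7.5). The same cyclase, or an ortholog with a tighter product profile, converts F2 as it forms into 6, which is collected in the pentane overlay. The steady low level of F2 should avoid substrate inhibition and hydrolysis, and steps 1 and 2 drop out.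

Step 4. Ozone may go on to attack the exocyclic methylene once the ring alkene is consumed, or oxygen-atom transfer (epoxidation) may compete at the hindered alkene. The fallback sets out from 6 and comes back at 8, separating oxidation and cleavage. Upjohn dihydroxylation (K2OsO4·2H2O cat., one equivalent of NMO, acetone/H2O, 0 °C) should hydroxylate the electron-rich, strained trisubstituted alkene first and give (1R,9S)-4,11,11-trimethyl-8-methylidenebicyclo[7.2.0]undecane-4,5-diol F3 (syn diol; carbinol configuration immaterial). Glycol cleavage with NaIO4 in THF/H2O then gives 8.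

Step 5. Hydride may also add to the methyl ketone, eroding the aldehyde/ketone chemoselectivity. The fallback sets out from 8 and comes back at 11, giving up the selective reduction. Both carbonyls are reduced with excess NaBH4 in MeOH at 0 °C to 4-[(1S,2R)-2-(3-hydroxybutyl)-3,3-dimethylcyclobutyl]pent-4-en-1-ol F4 (both epimers at the new carbinol, immaterial). The primary hydroxyl alone is esterified with one equivalent of linoleic acid 10 (DCC, cat. DMAP, CH2Cl2, −20 °C, steric preference for the primary carbinol) to give 4-[(1S,2R)-2-(3-hydroxybutyl)-3,3-dimethylcyclobutyl]pent-4-en-1-yl (9Z,12Z)-octadeca-9,12-dienoate F5. Dess–Martin periodinane (NaHCO3, CH2Cl2, 0 °C) then re-forms the methyl ketone and gives 11.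

**Further compounds**
F1 | step 3 | (2E,6E)-farnesyl monophosphate | CC(C)=CCC/C(C)=C/CC/C(C)=C/COP(=O)(O)O
F2 | step 3 | (2E,6E)-farnesyl diphosphate, formed and consumed in the flask (written as the free acid) | CC(C)=CCC/C(C)=C/CC/C(C)=C/COP(=O)(O)OP(=O)(O)O
F3 | step 4 | (1R,9S)-4,11,11-trimethyl-8-methylidenebicyclo[7.2.0]undecane-4,5-diol (syn diol) | CC1(O)C(O)CCC(=C)[C@H]2CC(C)(C)[C@@H]2CC1
F4 | step 5 | 4-[(1S,2R)-2-(3-hydroxybutyl)-3,3-dimethylcyclobutyl]pent-4-en-1-ol | C=C(CCCO)[C@H]1CC(C)(C)[C@@H]1CCC(C)O
F5 | step 5 | 4-[(1S,2R)-2-(3-hydroxybutyl)-3,3-dimethylcyclobutyl]pent-4-en-1-yl (9Z,12Z)-octadeca-9,12-dienoate | C=C(CCCOC(=O)CCCCCCC/C=C\C/C=C\CCCCC)[C@H]1CC(C)(C)[C@@H]1CCC(C)O
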